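A direct plan would set Cβ early by lipase monoacetylation of the prochiral 2-aryloxypropane-1,3-diol A1,
exchange the acetate for a silyl ether, oxidise to the α-aryloxy aldehyde A2, add a ring A aryl Grignard reagent,
reoxidise to the protected ketone A3 and unmask phenol, alcohol and acid in two further steps.
Its weakest steps would be: (a) the acetate-to-silyl exchange, four operations with no skeletal gain, in which a single
1,3-acyl or silyl shift would racemise a centre defined only by its protecting groups; (b) the Grignard addition to A2,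
where a basic reagent would meet an enolisable, β-eliminable aldehyde and make a carbinol centre that is at once destroyed;
(c) hydrogenolysis and acidolysis after A3, two steps on the most precious material with the labile α-aryloxy ketone in place.

**Plan of the new route**
The retrosynthesis first removes the ketone (Cα–H; the target becomes a threo 1,3-diol) and returns Cγ to an ester.
It then cuts Cα–Cβ (Claisen acylation of a ring B aryloxyacetate by a ring A aroyl chloride) and the O–Cβ ether bond (Williamson).
Rings A and B are bought as syringic and vanillic acid derivatives; no ring is formed at any stage.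
Enabling feature: Cβ–H lies between the ring A ketone carbon Cα and Cγ (an ester before reduction) and bears the ring B aryloxy oxygen.
In the β-keto ester it therefore racemises freely, and one transfer hydrogenation with dynamic kinetic resolution fixes it.
No protecting-group exchange defines the centre, no organometallic meets an α-aryloxy carbonyl, and the ketone appears only in the last, non-basic step.

Key step: step 4

Remark: the sense of induction in step 4 is assigned from the accepted model for aryl ketones with this catalyst family (ring A under the η6-arene); should the syn product form with the opposite hand, the (R,R) catalyst would be used with no other change.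

Step 1
Reactants: 1 vanillic acid (4-hydroxy-3-methoxybenzoic acid)
Product: 2 benzyl 4-hydroxy-3-methoxybenzoate
Conditions: BnBr (1.05 equiv.), KHCO3, DMF, 40 °C
Reagents that add atoms: benzyl bromide, BrCc1ccccc1
Why: SN2 alkylation of the carboxylate, which hydrogen carbonate forms while leaving the much less acidic phenol essentially protonated, should give the benzyl ester with the phenol free.

Step 2
Reactants: 2 benzyl 4-hydroxy-3-methoxybenzoate; 3 ethyl bromoacetate
Product: 4 ethyl {4-[(benzyloxy)carbonyl]-2-methoxyphenoxy}acetate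
Conditions: K2CO3, acetone, reflux
Reagents that add atoms: none
Why: Williamson ether synthesis of the phenoxide with a reactive α-bromo ester should form the O–Cβ bond, the aryl benzyl ester being inert to carbonate in acetone.

Step 3
Reactants: 4 ethyl {4-[(benzyloxy)carbonyl]-2-methoxyphenoxy}acetate (2.0 equiv.); 5 4-(benzyloxy)-3,5-dimethoxybenzoic acid
Product: 8 benzyl 4-{[1-[4-(benzyloxy)-3,5-dimethoxyphenyl]-3-ethoxy-1,3-dioxopropan-2-yl]oxy}-3-methoxybenzoate (racemic), via aroyl chloride 6 (not isolated), via lithium ester enolate 7 (not isolated)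
Conditions: 5, (COCl)2, DMF (cat.), CH2Cl2, 0 °C to rt, evaporation; 4, LiN(SiMe3)2 (2.0 equiv.), THF, −78 °C; then 6 in THF, −78 to −40 °C; AcOH, −78 °C
Reagents that add atoms: none
Why: Crossed Claisen condensation (C-acylation of an ester enolate by an acid chloride) should form the Cα–Cβ bond, the second equivalent of enolate deprotonating the more acidic product so that it is not acylated again, and the excess of 4 being recovered.

Step 4
Reactants: 8 benzyl 4-{[1-[4-(benzyloxy)-3,5-dimethoxyphenyl]-3-ethoxy-1,3-dioxopropan-2-yl]oxy}-3-methoxybenzoate (racemic)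
Product: 9 benzyl 4-{[(1R,2S)-1-[4-(benzyloxy)-3,5-dimethoxyphenyl]-3-ethoxy-1-hydroxy-3-oxopropan-2-yl]oxy}-3-methoxybenzoate (syn hydroxy ester; (2S,3R) in propanoate numbering)
Conditions: RuCl[(S,S)-TsDPEN](p-cymene) (2 mol%), HCO2H/Et3N (5:2), CH2Cl2, 30 °C
Reagents that add atoms: none
Why: Formate converts the 16-electron divalent ruthenium amide into the Ru–H/N–H species, which passes hydride and proton to the ring A ketone through a six-membered outer-sphere transition state (Noyori–Ikariya asymmetric transfer hydrogenation), while Et3N/Et3NH+ keeps the two enantiomers of 8 in rapid exchange through the enol of the 1,3-dicarbonyl unit, so the whole racemate should be drawn through the faster-reacting enantiomer (dynamic kinetic resolution). The closest known reaction type is the transfer-hydrogenative dynamic kinetic resolution of α-alkoxy β-keto esters to syn α-alkoxy β-hydroxy esters with this class of catalyst. No ring is closed; one C–H bond is formed at Cα. The carbinol centre (Cα, R) is set by the catalyst, the ketone lying with ring A under the η6-arene as in the reduction of simple aryl ketones, and Cβ (S here, R after step 5 through a change of CIP priorities only) is set by the choice the catalyst makes between the two equilibrating enantiomers, which favours the syn product. The step needs racemisation faster than reduction and a high syn preference: the first is secured by the Cβ–H lying between the ketone and ester carbonyl groups and bearing an aryloxy oxygen, the second is the normal outcome for α-oxygenated β-keto esters, and any anti isomer is a diastereomer that can be removed here or at diol 10. Once reduced, 9 has no 1,3-dicarbonyl hydrogen, so Cβ should be fixed under the reaction conditions, and both benzyl groups and both esters are inert to formate and Et3N.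

Step 5
Reactants: 9 benzyl 4-{[(1R,2S)-1-[4-(benzyloxy)-3,5-dimethoxyphenyl]-3-ethoxy-1-hydroxy-3-oxopropan-2-yl]oxy}-3-methoxybenzoate
Product: 10 benzyl 4-{[(1R,2R)-1-[4-(benzyloxy)-3,5-dimethoxyphenyl]-1,3-dihydroxypropan-2-yl]oxy}-3-methoxybenzoate
Conditions: LiBH4, THF, 0 °C to rt; aq. NH4Cl
Reagents that add atoms: none
Why: Chemoselective borohydride reduction should take the α-aryloxy, β-hydroxy (chelating) aliphatic ethyl ester to CH2OH while the conjugated, electron-rich aryl benzyl ester stays, no alcohol cosolvent being present to exchange it, and Cβ is not touched.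

Step 6
Reactants: 10 benzyl 4-{[(1R,2R)-1-[4-(benzyloxy)-3,5-dimethoxyphenyl]-1,3-dihydroxypropan-2-yl]oxy}-3-methoxybenzoate
Product: 11 4-{[(1R,2R)-1,3-dihydroxy-1-(4-hydroxy-3,5-dimethoxyphenyl)propan-2-yl]oxy}-3-methoxybenzoic acid
Conditions: H2 (1 atm), Pd/C (10 wt% palladium on carbon), EtOAc/EtOH, rt, stopped after two equivalents of H2
Reagents that add atoms: none
Why: Catalytic hydrogenolysis should cleave the benzyl ether and the benzyl ester together under neutral conditions, under which the secondary benzylic alcohol of β-aryl ether diols is normally retained.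

Step 7
Reactants: 11 4-{[(1R,2R)-1,3-dihydroxy-1-(4-hydroxy-3,5-dimethoxyphenyl)propan-2-yl]oxy}-3-methoxybenzoic acid
Product: 12 4-{[(2R)-3-hydroxy-1-(4-hydroxy-3,5-dimethoxyphenyl)-1-oxopropan-2-yl]oxy}-3-methoxybenzoic acid
Conditions: DDQ (1.1 equiv.), 1,4-dioxane, rt, dark; filtration, chromatography on silica
Reagents that add atoms: none
Why: Quinone dehydrogenation by hydride abstraction from the benzylic Cα–H para to the free ring A phenol should give the aryl ketone alone, since the Cγ alcohol and Cβ–H are not benzylic and ring B is deactivated by its carboxyl group, and the non-basic medium should leave the Cβ centre, now α to the ketone, unchanged.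

**Compound list**
1 | vanillic acid (4-hydroxy-3-methoxybenzoic acid) | COc1cc(C(=O)O)ccc1O | starting material
2 | benzyl 4-hydroxy-3-methoxybenzoate | COc1cc(C(=O)OCc2ccccc2)ccc1O | intermediate
3 | ethyl bromoacetate | CCOC(=O)CBr | starting material
4 | ethyl {4-[(benzyloxy)carbonyl]-2-methoxyphenoxy}acetate | CCOC(=O)COc1ccc(C(=O)OCc2ccccc2)cc1OC | intermediate
5 | 4-(benzyloxy)-3,5-dimethoxybenzoic acid | COc1cc(C(=O)O)cc(OC)c1OCc1ccccc1 | starting material
6 | 4-(benzyloxy)-3,5-dimethoxybenzoyl chloride | COc1cc(C(=O)Cl)cc(OC)c1OCc1ccccc1 | intermediate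
7 | lithium 2-{4-[(benzyloxy)carbonyl]-2-methoxyphenoxy}-1-ethoxyethen-1-olate (lithium enolate of 4) | CCOC(=COc1ccc(C(=O)OCc2ccccc2)cc1OC)O[Li] | intermediate
8 | benzyl 4-{[1-[4-(benzyloxy)-3,5-dimethoxyphenyl]-3-ethoxy-1,3-dioxopropan-2-yl]oxy}-3-methoxybenzoate (racemic) | CCOC(=O)C(Oc1ccc(C(=O)OCc2ccccc2)cc1OC)C(=O)c1cc(OC)c(OCc2ccccc2)c(OC)c1 | intermediate
9 | benzyl 4-{[(1R,2S)-1-[4-(benzyloxy)-3,5-dimethoxyphenyl]-3-ethoxy-1-hydroxy-3-oxopropan-2-yl]oxy}-3-methoxybenzoate | COc1cc(C(=O)OCc2ccccc2)ccc1O[C@H](C(=O)OCC)[C@H](O)c1cc(OC)c(OCc2ccccc2)c(OC)c1 | intermediate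
10 | benzyl 4-{[(1R,2R)-1-[4-(benzyloxy)-3,5-dimethoxyphenyl]-1,3-dihydroxypropan-2-yl]oxy}-3-methoxybenzoate | COc1cc(C(=O)OCc2ccccc2)ccc1O[C@H](CO)[C@H](O)c1cc(OC)c(OCc2ccccc2)c(OC)c1 | intermediate
11 | 4-{[(1R,2R)-1,3-dihydroxy-1-(4-hydroxy-3,5-dimethoxyphenyl)propan-2-yl]oxy}-3-methoxybenzoic acid | COc1cc(C(=O)O)ccc1O[C@H](CO)[C@H](O)c1cc(OC)c(O)c(OC)c1 | intermediate
12 | 4-{[(2R)-3-hydroxy-1-(4-hydroxy-3,5-dimethoxyphenyl)-1-oxopropan-2-yl]oxy}-3-methoxybenzoic acid | COc1cc(C(=O)O)ccc1O[C@H](CO)C(=O)c1cc(OC)c(O)c(OC)c1 | target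

**Step count**
Total: 7 steps. Longest linear sequence: 7 steps (1 → 2 → 4 → 8 → 9 → 10 → 11 → 12); acid 5 enters in step 3 after activation in the flask.

**Steps most likely to fail**

Step 4. The reduction may be slow on the electron-rich ring A ketone, or the catalyst may discriminate poorly between the two equilibrating enantiomers, which would leave Cβ partly in the wrong configuration. The fallback replaces catalyst control by auxiliary control (Evans syn-aldol); it sets out from 4 and comes back to the route at 10, so steps 3 to 5 are bypassed. Selective saponification of the aliphatic ethyl ester of 4 (LiOH, 1 equiv., THF/H2O, 0 °C) would give {4-[(benzyloxy)carbonyl]-2-methoxyphenoxy}acetic acid F1. Activation as the pivalic mixed anhydride (PivCl, Et3N, THF, −20 °C) and acylation of lithiated (S)-4-benzyl-1,3-oxazolidin-2-one would give (4S)-4-benzyl-3-({4-[(benzyloxy)carbonyl]-2-methoxyphenoxy}acetyl)-1,3-oxazolidin-2-one F2. Its Z boron enolate (Bu2BOTf, iPr2NEt, CH2Cl2, −78 to 0 °C) would add to commercial 4-(benzyloxy)-3,5-dimethoxybenzaldehyde (COc1cc(C=O)cc(OC)c1OCc1ccccc1) to give the syn adduct benzyl 4-{[(1R,2S)-1-[4-(benzyloxy)-3,5-dimethoxyphenyl]-3-[(4S)-4-benzyl-2-oxo-1,3-oxazolidin-3-yl]-1-hydroxy-3-oxopropan-2-yl]oxy}-3-methoxybenzoate F3. Reductive removal of the auxiliary (LiBH4, THF with a trace of water, 0 °C) would then deliver diol 10.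

Step 3. O-acylation of the enolate, a second acylation, or Claisen self-condensation of 4 may compete with the wanted C-acylation. The fallback reaches the same carbon skeleton by aldol addition and oxidation; it sets out from 4 and comes back at 8. The lithium enolate 7 (1 equiv. LiN(SiMe3)2, THF, −78 °C) would be added to commercial 4-(benzyloxy)-3,5-dimethoxybenzaldehyde to give ethyl 3-[4-(benzyloxy)-3,5-dimethoxyphenyl]-2-{4-[(benzyloxy)carbonyl]-2-methoxyphenoxy}-3-hydroxypropanoate F4 as a mixture of stereoisomers, all of which are serviceable. Dess–Martin periodinane (CH2Cl2, rt) would oxidise it to 8.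

Step 7. Over-oxidation of the free ring A phenol (quinone methide or quinone formation with loss of the side chain) or loss of configuration at Cβ during isolation may erode the product. The fallback inverts the order of oxidation and deprotection; it sets out from 10 and comes back at 12. The secondary benzylic alcohol of the still protected diol 10 would be oxidised first (4-acetamido-TEMPO, 5 mol%, HNO3 and HCl, 10 mol% each, O2, MeCN/H2O, 45 °C; a nitroxyl/oxoammonium system known to prefer the secondary benzylic over the primary alcohol of β-aryl ether diols) to give benzyl 4-{[(2R)-1-[4-(benzyloxy)-3,5-dimethoxyphenyl]-3-hydroxy-1-oxopropan-2-yl]oxy}-3-methoxybenzoate F5. Neutral hydrogenolysis (H2, 1 atm, Pd/C (10 wt% palladium on carbon), EtOAc, rt, stopped after two equivalents) would then give 12, and no free electron-rich phenol would be exposed to an oxidant in this order.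

**Further compounds**
F1 | step 4 | {4-[(benzyloxy)carbonyl]-2-methoxyphenoxy}acetic acid | COc1cc(C(=O)OCc2ccccc2)ccc1OCC(=O)O
F2 | step 4 | (4S)-4-benzyl-3-({4-[(benzyloxy)carbonyl]-2-methoxyphenoxy}acetyl)-1,3-oxazolidin-2-one | COc1cc(C(=O)OCc2ccccc2)ccc1OCC(=O)N1[C@@H](Cc2ccccc2)COC1=O
F3 | step 4 | benzyl 4-{[(1R,2S)-1-[4-(benzyloxy)-3,5-dimethoxyphenyl]-3-[(4S)-4-benzyl-2-oxo-1,3-oxazolidin-3-yl]-1-hydroxy-3-oxopropan-2-yl]oxy}-3-methoxybenzoate | COc1cc(C(=O)OCc2ccccc2)ccc1O[C@H](C(=O)N1[C@@H](Cc2ccccc2)COC1=O)[C@H](O)c1cc(OC)c(OCc2ccccc2)c(OC)c1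
F4 | step 3 | ethyl 3-[4-(benzyloxy)-3,5-dimethoxyphenyl]-2-{4-[(benzyloxy)carbonyl]-2-methoxyphenoxy}-3-hydroxypropanoate (mixture of stereoisomers) | CCOC(=O)C(Oc1ccc(C(=O)OCc2ccccc2)cc1OC)C(O)c1cc(OC)c(OCc2ccccc2)c(OC)c1
F5 | step 7 | benzyl 4-{[(2R)-1-[4-(benzyloxy)-3,5-dimethoxyphenyl]-3-hydroxy-1-oxopropan-2-yl]oxy}-3-methoxybenzoate | COc1cc(C(=O)OCc2ccccc2)ccc1O[C@H](CO)C(=O)c1cc(OC)c(OCc2ccccc2)c(OC)c1
A1 | direct plan | tert-butyl 4-[(1,3-dihydroxypropan-2-yl)oxy]-3-methoxybenzoate | COc1cc(C(=O)OC(C)(C)C)ccc1OC(CO)CO
A2 | direct plan | tert-butyl 4-{[(2R)-1-[(tert-butyldimethylsilyl)oxy]-3-oxopropan-2-yl]oxy}-3-methoxybenzoate | COc1cc(C(=O)OC(C)(C)C)ccc1O[C@H](CO[Si](C)(C)C(C)(C)C)C=O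
A3 | direct plan | tert-butyl 4-{[(2R)-1-[4-(benzyloxy)-3,5-dimethoxyphenyl]-3-[(tert-butyldimethylsilyl)oxy]-1-oxopropan-2-yl]oxy}-3-methoxybenzoate | COc1cc(C(=O)OC(C)(C)C)ccc1O[C@H](CO[Si](C)(C)C(C)(C)C)C(=O)c1cc(OC)c(OCc2ccccc2)c(OC)c1
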